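**Plan**
- Cuts, in order: the C15–O ether bond between the labdane half (isocupressic acid) and the eudesmane half (cryptomeridiol). Then C14–C15 and C13–C16, back to a C13≡C14 alkyne. Last C4–C5 and C9–C10, which opens labdane rings A and B to an acyclic (E,E)-dienyne 2-methyl-3-oxo ester.
- Enabling feature: in ring A the quaternary C4 carries the axial C19 carboxyl and the equatorial C18 methyl, next to an unsubstituted C3 that can hold a ketone. C4, C5, C10 and C9 are contiguous centres of a trans-decalin, and ring B ends in the C8=C17 methylene. This is the pattern left by a C4 ketoester radical that passes through C5=C10 and C8=C9 and is terminated by Cu(II).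
- Forward: the chain is joined at C11–C12 and C1–C2, then ring A and ring B close in one flask and C3 is deoxygenated. The alkyne becomes the 13E allylic bromide, the bought eudesmane decalin is attached through oxygen, and C19 is taken to the acid last.
- Stereochemistry: labdane C4 comes from the 8-phenylmenthyl ester, and C5, C10 and C9 follow by chair–chair relay from the E,E-diene. 13E comes from syn carboalumination. Eudesmane C5′, C7′ and C10′ come from (+)-β-eudesmol and C4′ from α-face hydration.

Key step: step 6

Numbering: labdane numbering is used for the left half and primed eudesmane numbering for the right half.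

Assumption: the unchelated 2-methyl ketoester radical is taken to react in the W-shaped rotamer, with the ester C=O turned away from C3 and the ketone C=O turned away from C19. With the usual stacked ester conformation, the (1S,2R,5S)-auxiliary then leaves open the face that gives the 4β-carboxyl, 10β-methyl (normal labdane) series. This choice of rotamer fixes the antipode of the auxiliary and rests on a model only.

**Step 1**
Reactants: 1 geranyl bromide; 2 1-(trimethylsilyl)propyne
Product: 4 (5E)-6,10-dimethyl-1-(trimethylsilyl)undeca-5,9-dien-1-yne, via lithiated silylpropyne 3 (not isolated)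
Conditions: 2, n-BuLi, THF, −78 to −20 °C; then 1, −78 °C to rt
Reagents that add atoms: n-butyllithium, [Li]CCCC (gives only the lithium of 3; none of its atoms stays in 4)
Why: Propargylic lithiation followed by SN2 alkylation with a primary allylic bromide is a standard 1,5-enyne synthesis, in which the silyl group directs attack to the propargylic rather than the allenic terminus and the E alkene of 1 is untouched (C11–C12 bond).

**Step 2**
Reactants: 4 silyl dienyne
Product: 5 (2E,6E)-2,6-dimethyl-11-(trimethylsilyl)undeca-2,6-dien-10-yn-1-ol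
Conditions: SeO2 (cat), t-BuOOH, salicylic acid (cat), CH2Cl2, 0 °C to rt, stopped at partial conversion
Reagents that add atoms: tert-butyl hydroperoxide, CC(C)(C)OO (the oxygen atom, passed on through SeO2)
Why: The catalytic Riley allylic oxidation (ene reaction, then [2,3]-sigmatropic shift) hydroxylates the E-methyl of the more accessible terminal isopropylidene unit of polyprenyl chains, and the [2,3] shift fixes the E geometry of the new allylic alcohol.

**Step 3**
Reactants: 5 allylic alcohol
Product: 6 (5E,9E)-11-bromo-6,10-dimethyl-1-(trimethylsilyl)undeca-5,9-dien-1-yne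
Conditions: CBr4, PPh3, CH2Cl2, −20 to 0 °C
Reagents that add atoms: carbon tetrabromide, BrC(Br)(Br)Br
Why: The Appel reaction replaces a primary allylic hydroxyl by SN2 at low temperature without allylic transposition or E/Z loss, and the silylalkyne is inert to it.

**Step 4**
Reactants: 7 (+)-8-phenylmenthol (1S,2R,5S); 8 ethyl 2-methylacetoacetate
Product: 9 (1S,2R,5S)-8-phenylmenthyl 2-methyl-3-oxobutanoate (C2 epimers)
Conditions: DMAP (0.3 equiv), toluene, reflux, 4 Å sieves in the return line
Reagents that add atoms: none
Why: DMAP-catalysed transesterification of β-ketoesters runs through an acylketene, so even a hindered secondary alcohol is acylated, the carbinol centre is not touched, and the epimeric C2 is of no consequence because it later becomes a planar radical.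

**Step 5**
Reactants: 9 8-phenylmenthyl 2-methylacetoacetate; 6 allylic bromide
Product: 11 (1S,2R,5S)-8-phenylmenthyl (6E,10E)-2,6,10-trimethyl-3-oxo-15-(trimethylsilyl)pentadeca-6,10-dien-14-ynoate (C2 epimers), via sodium lithium dienediolate 10 (not isolated)
Conditions: NaH, THF, 0 °C; n-BuLi, 0 °C; then 6, 0 °C to rt; AcOH quench
Reagents that add atoms: sodium hydride, [Na+].[H-], and n-butyllithium, [Li]CCCC (give only the counter-ions of 10; none of their atoms stays in 11)
Why: In the Weiler dianion alkylation only the more basic terminal carbon of the dienediolate attacks the allylic bromide by SN2, which forms the C1–C2 bond and keeps both E alkenes.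

**Step 6**
Reactants: 11 acyclic dienynyl 2-methyl-β-ketoester
Product: 12 (1S,2R,5S)-8-phenylmenthyl 3-oxo-14-(trimethylsilyl)-15,16-dinorlabd-8(17)-en-13-yn-19-oate (4α-CH3, 4β-ester axial, 5α-H, 9α-H, 10β-CH3)
Conditions: Mn(OAc)3·2H2O (2.2 equiv), Cu(OAc)2·H2O (1.0 equiv, about 0.1 M), degassed AcOH, 25 °C
Reagents that add atoms: none
Why: Mn(III) oxidises the enolate of 11 (slow enolisation, fast electron transfer, as for other 2-alkyl-3-oxo esters) to the free, electrophilic tertiary C4 radical, which adds to C5 of the C5=C10 alkene; the tertiary C10 radical then adds to C9 of the C8=C9 alkene, and the tertiary C8 radical is taken up by Cu(OAc)2 as an alkylcopper(III) species that loses a C17 hydrogen by syn β-elimination to leave the C8=C17 methylene. The closest known reaction type is the Mn(OAc)3/Cu(OAc)2 oxidative free-radical polyene cyclization of 2-methyl-3-oxo polyenoates to 3-oxo-4-carboalkoxy-8(17)-ene trans-decalins, a reaction class in which 8-phenylmenthyl esters have also served as the source of facial bias. Ring A closes 6-endo-trig (C4–C5) and ring B closes 6-endo-trig (C10–C9), the endo mode being imposed each time by the methyl group on the inner alkene carbon (C10, then C8). C4 is set by the auxiliary, whose phenyl ring stacks over one face of the planar ketoester radical so that C5 bonds to the open face, and the ester ends axial (C19, β) because the unchelated radical reacts with its ketone C=O turned away from the ester and syn to the C18 methyl, the group syn to that C=O becoming equatorial in the chair; C5 and C10 follow from the E C5=C10 alkene in a chair–chair array (trans fusion, C20 cis to C19), and C9 follows from the equatorial placement of the C11 chain. No Lewis acid is added, because a chelated syn-dicarbonyl radical would hold the ester syn to the ketone C=O and so deliver it equatorial. The step needs facial selectivity (secured by the auxiliary), a halt after two rings (a full equivalent of Cu(II) should oxidise the C8 radical faster than it adds 5-exo-dig to C13, and the silyl cap keeps copper off the alkyne terminus) and elimination toward C17 (the usual course of Cu(II) with tertiary radicals).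

**Step 7**
Reactants: 12 bicyclic 3-ketone
Product: 13 the 3β-alcohol of 12 (3β-OH equatorial)
Conditions: NaBH4, EtOH–THF, 0 °C
Reagents that add atoms: none
Why: In this borohydride reduction of a hindered cyclohexanone, hydride arrives axially from the α face, away from the axial C19 ester and the C10 methyl, to give the equatorial 3β-alcohol, whose configuration does not matter because the centre is removed in step 9.

**Step 8**
Reactants: 13 3β-alcohol
Product: 14 the 3β-O-(phenoxythiocarbonyl) derivative of 13
Conditions: PhOC(S)Cl, pyridine, DMAP (cat), CH2Cl2, rt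
Reagents that add atoms: O-phenyl chlorothionoformate, S=C(Cl)Oc1ccccc1
Why: Thionocarbonate formation under amine catalysis is the mild activation for a Barton–McCombie deoxygenation, and it avoids the alkoxide conditions of xanthate formation that could trigger retro-aldol opening of this β-hydroxy ester.

**Step 9**
Reactants: 14 thionocarbonate
Product: 15 (1S,2R,5S)-8-phenylmenthyl 14-(trimethylsilyl)-15,16-dinorlabd-8(17)-en-13-yn-19-oate
Conditions: Bu3SnH, AIBN (cat), toluene, 90 °C
Reagents that add atoms: none
Why: In the Barton–McCombie deoxygenation the stannyl radical adds to C=S and the released secondary C3 radical takes hydrogen from the stannane, with no unsaturation within reach of C3 and with the silyl cap protecting the alkyne from hydrostannation.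

**Step 10**
Reactants: 15 silylalkyne
Product: 16 (1S,2R,5S)-8-phenylmenthyl 15,16-dinorlabd-8(17)-en-13-yn-19-oate (terminal alkyne)
Conditions: K2CO3 (cat), MeOH–THF, rt
Reagents that add atoms: none
Why: Carbonate-catalysed methanolysis cleaves the alkynyl C–Si bond selectively, while the axial ester on a quaternary carbon is far too hindered to transesterify.

**Step 11**
Reactants: 16 terminal alkyne
Product: 19 (1S,2R,5S)-8-phenylmenthyl (13E)-15-hydroxylabda-8(17),13-dien-19-oate, via alkenyl dimethylalane 17 (not isolated), via lithium alkenyl butyl alanate 18 (not isolated)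
Conditions: AlMe3 (3 equiv), Cp2ZrCl2 (0.25 equiv), CH2Cl2, 0 °C to rt; volatiles removed; n-BuLi, hexane–THF, −78 to 0 °C; (CH2O)n, rt; aq Rochelle salt
Reagents that add atoms: trimethylaluminium, C[Al](C)C (C16 methyl; the AlMe2 group only in 17 and 18); formaldehyde from paraformaldehyde, C=O (C15 and its oxygen); n-butyllithium, [Li]CCCC (only in 18)
Why: The Negishi zirconium-catalysed carboalumination adds methyl and aluminium syn across the terminal alkyne with aluminium on C14, which fixes 13E, and the derived alanate is hydroxymethylated with retention, while the 1,1-disubstituted C8=C17 alkene and the hindered ester stay passive.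

**Step 12**
Reactants: 19 allylic alcohol
Product: 21 (1S,2R,5S)-8-phenylmenthyl (13E)-15-bromolabda-8(17),13-dien-19-oate, via allylic mesylate 20 (not isolated)
Conditions: MsCl, Et3N, THF, −40 °C; then LiBr, THF, 0 °C
Reagents that add atoms: lithium bromide, [Li+].[Br-]; methanesulfonyl chloride, CS(=O)(=O)Cl (only in 20)
Why: Mesylation and in situ SN2 displacement by bromide at or below 0 °C is the standard neutral route to primary allylic bromides without SN2′ transposition or E/Z scrambling.

**Step 13**
Reactants: 22 (+)-β-eudesmol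
Product: 23 β-eudesmol 11′-O-triethylsilyl ether
Conditions: TESOTf, 2,6-lutidine, CH2Cl2, −78 to 0 °C
Reagents that add atoms: triethylsilyl triflate, CC[Si](CC)(CC)OS(=O)(=O)C(F)(F)F
Why: Silyl triflate with lutidine is the standard silylation of tertiary alcohols, and the buffer prevents acid-induced migration of the exocyclic alkene.

**Step 14**
Reactants: 23 silylated β-eudesmol
Product: 25 cryptomeridiol 11′-O-triethylsilyl ether (4′α-OH equatorial, 4′β-CH3), via organomercurial 24 (not isolated)
Conditions: Hg(OAc)2, THF–H2O (1:1), rt; then 3 M NaOH, NaBH4, 0 °C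
Reagents that add atoms: water, O; mercury(II) acetate, CC(=O)O[Hg]OC(C)=O (only in 24)
Why: In the oxymercuration–demercuration (Markovnikov hydration) water attacks the tertiary C4′ of the mercurinium ion along the equatorial α trajectory, because the axial β approach is blocked by the syn-axial C10′ methyl, which sets the 4′α-hydroxyl.

**Step 15**
Reactants: 25 cryptomeridiol 11′-O-TES ether; 21 C15 allylic bromide
Product: 27 (1S,2R,5S)-8-phenylmenthyl (13E)-15-[(11′-triethylsilyloxyeudesman-4′α-yl)oxy]labda-8(17),13-dien-19-oate, via potassium alkoxide 26 (not isolated)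
Conditions: 25, KH, 18-crown-6, THF, 0 °C; then 21, 0 °C to rt
Reagents that add atoms: potassium hydride, [K+].[H-] (gives only the potassium of 26; none of its atoms stays in 27)
Why: In this Williamson ether synthesis the crown-separated potassium alkoxide of the equatorial tertiary alcohol attacks the primary allylic bromide by SN2, the ester has no α-hydrogen and is too hindered to be attacked, and C4′ keeps its configuration because its C–O bond is never broken.

**Step 16**
Reactants: 27 coupled ester
Product: 28 (13E)-15-[(11′-triethylsilyloxyeudesman-4′α-yl)oxy]labda-8(17),13-dien-19-ol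
Conditions: LiAlH4, THF, reflux; Fieser work-up
Reagents that add atoms: none
Why: Hydride reduction is the usual way to cleave axial C19 esters that resist hydrolysis, it frees the auxiliary for reuse, and the alkenes, the allylic ether and the tertiary silyl ether are inert to it.

**Step 17**
Reactants: 28 C19 alcohol
Product: 29 the corresponding labda-8(17),13-dien-19-al
Conditions: TPAP (5 mol %), NMO, 4 Å sieves, CH2Cl2, rt
Reagents that add atoms: none
Why: The Ley–Griffith oxidation takes hindered neopentyl-type primary alcohols to aldehydes under neutral conditions that spare the alkenes, the allylic ether and the silyl ether, and C4 cannot epimerise because it is quaternary.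

**Step 18**
Reactants: 29 C19 aldehyde
Product: 30 (13E)-15-[(11′-triethylsilyloxyeudesman-4′α-yl)oxy]labda-8(17),13-dien-19-oic acid
Conditions: NaClO2, NaH2PO4, 2-methyl-2-butene (large excess), t-BuOH–H2O, rt
Reagents that add atoms: sodium chlorite, [Na+].[O-]Cl=O
Why: The Pinnick oxidation converts even hindered aldehydes to acids at mild pH, and the alkene scavenger removes the hypochlorous acid that could otherwise attack the two alkenes of the substrate.

**Step 19**
Reactants: 30 silylated acid
Product: 31 target CNP0156875.1, (4S,5R,9S,10R,13E)-15-{[(4′R,5′R,7′R,10′R)-11′-hydroxyeudesman-4′-yl]oxy}labda-8(17),13-dien-19-oic acid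
Conditions: TBAF (4 equiv), THF, rt to 40 °C; pH 5 buffer work-up
Reagents that add atoms: none
Why: Fluoride-driven desilylation removes the tertiary triethylsilyl ether under non-acidic conditions, so the ionisable tertiary-alkyl allyl ether and the exocyclic alkene are not put at risk.

**Compound list**
1 | geranyl bromide | CC(C)=CCC/C(C)=C/CBr | starting material
2 | 1-(trimethylsilyl)propyne | CC#C[Si](C)(C)C | starting material
3 | 3-lithio-1-(trimethylsilyl)propyne | [Li]CC#C[Si](C)(C)C | intermediate
4 | (5E)-6,10-dimethyl-1-(trimethylsilyl)undeca-5,9-dien-1-yne | CC(C)=CCC/C(C)=C/CCC#C[Si](C)(C)C | intermediate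
5 | (2E,6E)-2,6-dimethyl-11-(trimethylsilyl)undeca-2,6-dien-10-yn-1-ol | OC/C(C)=C/CC/C(C)=C/CCC#C[Si](C)(C)C | intermediate
6 | (5E,9E)-11-bromo-6,10-dimethyl-1-(trimethylsilyl)undeca-5,9-dien-1-yne | BrC/C(C)=C/CC/C(C)=C/CCC#C[Si](C)(C)C | intermediate
7 | (+)-8-phenylmenthol, (1S,2R,5S) | CC(C)(c1ccccc1)[C@H]1CC[C@H](C)C[C@@H]1O | starting material
8 | ethyl 2-methylacetoacetate | CCOC(=O)C(C)C(C)=O | starting material
9 | 8-phenylmenthyl 2-methyl-3-oxobutanoate (C2 epimers) | CC(C)(c1ccccc1)[C@H]1CC[C@H](C)C[C@@H]1OC(=O)C(C)C(C)=O | intermediate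
10 | sodium lithium dienediolate of 9 | C=C([O-])C(C)=C([O-])O[C@H]1C[C@@H](C)CC[C@@H]1C(C)(C)c1ccccc1.[Na+].[Li+] | intermediate
11 | 8-phenylmenthyl (6E,10E)-2,6,10-trimethyl-3-oxo-15-(trimethylsilyl)pentadeca-6,10-dien-14-ynoate (C2 epimers) | CC(C)(c1ccccc1)[C@H]1CC[C@H](C)C[C@@H]1OC(=O)C(C)C(=O)CC/C(C)=C/CC/C(C)=C/CCC#C[Si](C)(C)C | intermediate
12 | 8-phenylmenthyl 3-oxo-14-(trimethylsilyl)-15,16-dinorlabd-8(17)-en-13-yn-19-oate | C=C1CC[C@@H]2[C@](C)(CCC(=O)[C@]2(C)C(=O)O[C@H]3C[C@@H](C)CC[C@@H]3C(C)(C)c3ccccc3)[C@H]1CCC#C[Si](C)(C)C | intermediate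
13 | 3β-hydroxy derivative | C=C1CC[C@@H]2[C@](C)(CC[C@H](O)[C@]2(C)C(=O)O[C@H]3C[C@@H](C)CC[C@@H]3C(C)(C)c3ccccc3)[C@H]1CCC#C[Si](C)(C)C | intermediate
14 | 3β-O-(phenoxythiocarbonyl) derivative | C=C1CC[C@@H]2[C@](C)(CC[C@H](OC(=S)Oc3ccccc3)[C@]2(C)C(=O)O[C@H]3C[C@@H](C)CC[C@@H]3C(C)(C)c3ccccc3)[C@H]1CCC#C[Si](C)(C)C | intermediate
15 | 8-phenylmenthyl 14-(trimethylsilyl)-15,16-dinorlabd-8(17)-en-13-yn-19-oate | C=C1CC[C@@H]2[C@](C)(CCC[C@]2(C)C(=O)O[C@H]3C[C@@H](C)CC[C@@H]3C(C)(C)c3ccccc3)[C@H]1CCC#C[Si](C)(C)C | intermediate
16 | 8-phenylmenthyl 15,16-dinorlabd-8(17)-en-13-yn-19-oate | C=C1CC[C@@H]2[C@](C)(CCC[C@]2(C)C(=O)O[C@H]3C[C@@H](C)CC[C@@H]3C(C)(C)c3ccccc3)[C@H]1CCC#C | intermediate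
17 | (13E)-14-(dimethylalumanyl)-15-norlabda-8(17),13-dien-19-oate of 8-phenylmenthol | C=C1CC[C@@H]2[C@](C)(CCC[C@]2(C)C(=O)O[C@H]3C[C@@H](C)CC[C@@H]3C(C)(C)c3ccccc3)[C@H]1CC/C(C)=C/[Al](C)C | intermediate
18 | lithium butyl(dimethyl)alanate of 17 | C=C1CC[C@@H]2[C@](C)(CCC[C@]2(C)C(=O)O[C@H]3C[C@@H](C)CC[C@@H]3C(C)(C)c3ccccc3)[C@H]1CC/C(C)=C/[Al-](C)(C)CCCC.[Li+] | intermediate
19 | 8-phenylmenthyl (13E)-15-hydroxylabda-8(17),13-dien-19-oate | C=C1CC[C@@H]2[C@](C)(CCC[C@]2(C)C(=O)O[C@H]3C[C@@H](C)CC[C@@H]3C(C)(C)c3ccccc3)[C@H]1CC/C(C)=C/CO | intermediate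
20 | 15-O-mesylate of 19 | C=C1CC[C@@H]2[C@](C)(CCC[C@]2(C)C(=O)O[C@H]3C[C@@H](C)CC[C@@H]3C(C)(C)c3ccccc3)[C@H]1CC/C(C)=C/COS(C)(=O)=O | intermediate
21 | 8-phenylmenthyl (13E)-15-bromolabda-8(17),13-dien-19-oate | C=C1CC[C@@H]2[C@](C)(CCC[C@]2(C)C(=O)O[C@H]3C[C@@H](C)CC[C@@H]3C(C)(C)c3ccccc3)[C@H]1CC/C(C)=C/CBr | intermediate
22 | (+)-β-eudesmol | C=C1CCC[C@]2(C)CC[C@@H](C(C)(C)O)C[C@H]21 | starting material
23 | β-eudesmol 11′-O-triethylsilyl ether | C=C1CCC[C@]2(C)CC[C@@H](C(C)(C)O[Si](CC)(CC)CC)C[C@H]21 | intermediate
24 | 15′-(acetoxymercurio)cryptomeridiol 11′-O-triethylsilyl ether | O[C@]1(C[Hg]OC(C)=O)CCC[C@]2(C)CC[C@@H](C(C)(C)O[Si](CC)(CC)CC)C[C@H]21 | intermediate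
25 | cryptomeridiol 11′-O-triethylsilyl ether | O[C@]1(C)CCC[C@]2(C)CC[C@@H](C(C)(C)O[Si](CC)(CC)CC)C[C@H]21 | intermediate
26 | potassium 4′-alkoxide of 25 | [K+].[O-][C@]1(C)CCC[C@]2(C)CC[C@@H](C(C)(C)O[Si](CC)(CC)CC)C[C@H]21 | intermediate
27 | coupled ether, C19 8-phenylmenthyl ester, 11′-O-TES | C=C1CC[C@@H]2[C@](C)(CCC[C@]2(C)C(=O)O[C@H]3C[C@@H](C)CC[C@@H]3C(C)(C)c3ccccc3)[C@H]1CC/C(C)=C/CO[C@]1(C)CCC[C@]2(C)CC[C@@H](C(C)(C)O[Si](CC)(CC)CC)C[C@H]21 | intermediate
28 | coupled ether, C19 primary alcohol, 11′-O-TES | C=C1CC[C@@H]2[C@](C)(CCC[C@]2(C)CO)[C@H]1CC/C(C)=C/CO[C@]1(C)CCC[C@]2(C)CC[C@@H](C(C)(C)O[Si](CC)(CC)CC)C[C@H]21 | intermediate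
29 | coupled ether, C19 aldehyde, 11′-O-TES | C=C1CC[C@@H]2[C@](C)(CCC[C@]2(C)C=O)[C@H]1CC/C(C)=C/CO[C@]1(C)CCC[C@]2(C)CC[C@@H](C(C)(C)O[Si](CC)(CC)CC)C[C@H]21 | intermediate
30 | coupled ether, C19 acid, 11′-O-TES | C=C1CC[C@@H]2[C@](C)(CCC[C@]2(C)C(=O)O)[C@H]1CC/C(C)=C/CO[C@]1(C)CCC[C@]2(C)CC[C@@H](C(C)(C)O[Si](CC)(CC)CC)C[C@H]21 | intermediate
31 | CNP0156875.1 | C=C1CC[C@@H]2[C@](C)(CCC[C@]2(C)C(=O)O)[C@H]1CC/C(C)=C/CO[C@]1(C)CCC[C@]2(C)CC[C@@H](C(C)(C)O)C[C@H]21 | target

**Step count**
Total step count: 19. Longest linear sequence: 16 steps (steps 1–3, 5–12 and 15–19, from geranyl bromide).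

**Steps most likely to fail**

Step 6. Facial selectivity may erode at 25 °C, because rotamers of the open radical about the C4–C19 bond present different faces to the phenyl shield. The cascade may also end badly: Mn(III) may over-oxidise the C8 radical, or that radical may add on to the alkyne before Cu(II) reaches it.

The fallback sets out from 11 and comes back at 12. It replaces oxidative radical generation by a phenylselanyl group-transfer chain run cold. The sodium enolate of 11 (NaH, THF, 0 °C) is selenenylated with PhSeCl to the 2-methyl-2-(phenylselanyl) ketoester F1. Initiation with Et3B and air (or visible light) in CH2Cl2 at about −40 °C breaks the weak C4–Se bond. The same two 6-endo closures follow, and the C8 radical abstracts PhSe from a further molecule of F1 to give the 8-(phenylselanyl) bicycle F2 as C8 epimers. Oxidation with H2O2 and pyridine at 0 °C then triggers selenoxide syn-elimination, which should go toward the freely rotating C17 methyl rather than into the chair, and this gives 12. The low temperature should sharpen the rotamer and face discrimination, and no metal oxidant is present to divert the C8 radical.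

Step 15. The hindered tertiary alkoxide may act as a base and cause 1,4-elimination of HBr from the allylic bromide. It may also attack in the SN2′ sense faster than it substitutes at C15.

The fallback sets out from 25 and 16 and comes back at 27. It joins the halves at C14–C15 instead of at O–C15. Alcohol 25 is converted with DMSO, Ac2O and AcOH at rt (Pummerer-type alkylation, which tolerates tertiary alcohols) into the methylthiomethyl ether F3. SO2Cl2 in CH2Cl2 at −78 °C turns this into the chloromethyl ether F4. Alkyne 16 is carboaluminated as in step 11, and the alkenylalane 17 is treated directly with F4 at 0 °C. Alkenylalanes are known to be alkylated with retention by chloromethyl ethers, so 27 should result with the 13E geometry intact, and neither the allylic bromide nor a free alkoxide is needed.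

Step 14. Water may attack the mercurinium ion with poor α/β selectivity, and the silyl ether may be partly lost in the aqueous Hg(II)/acetic acid medium.

The fallback sets out from 23 and comes back at 25. It separates face selection from C–O bond placement. Epoxidation with m-CPBA and NaHCO3 in CH2Cl2 at 0 °C should occur from the α face, anti to the axial C10′ methyl, to give the 4′α,15′-epoxide F5, which can be purified from any β-epoxide. LiAlH4 (or LiEt3BH) in THF opens it at the primary C15′ to give 25.

**Further compounds**
F1 | step 6 | 8-phenylmenthyl (6E,10E)-2,6,10-trimethyl-3-oxo-2-(phenylselanyl)-15-(trimethylsilyl)pentadeca-6,10-dien-14-ynoate (C2 epimers) | CC(C)(c1ccccc1)[C@H]1CC[C@H](C)C[C@@H]1OC(=O)C(C)([Se]c1ccccc1)C(=O)CC/C(C)=C/CC/C(C)=C/CCC#C[Si](C)(C)C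
F2 | step 6 | 8-phenylmenthyl 3-oxo-8-(phenylselanyl)-14-(trimethylsilyl)-15,16-dinorlabd-13-yn-19-oate (C8 epimers) | CC1([Se]c4ccccc4)CC[C@@H]2[C@](C)(CCC(=O)[C@]2(C)C(=O)O[C@H]3C[C@@H](C)CC[C@@H]3C(C)(C)c3ccccc3)[C@H]1CCC#C[Si](C)(C)C
F3 | step 15 | cryptomeridiol 4′-O-(methylthiomethyl) 11′-O-triethylsilyl diether | CSCO[C@]1(C)CCC[C@]2(C)CC[C@@H](C(C)(C)O[Si](CC)(CC)CC)C[C@H]21
F4 | step 15 | cryptomeridiol 4′-O-(chloromethyl) 11′-O-triethylsilyl diether | ClCO[C@]1(C)CCC[C@]2(C)CC[C@@H](C(C)(C)O[Si](CC)(CC)CC)C[C@H]21
F5 | step 14 | 4′α,15′-epoxyeudesman-11′-ol triethylsilyl ether | C1O[C@@]12CCC[C@]3(C)CC[C@@H](C(C)(C)O[Si](CC)(CC)CC)C[C@H]32
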